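**Retrosynthetic overview**
- The strategy rests on the C8–C8' bond: two adjacent CH stereocentres of like (R,R) configuration, each bearing the same C9 CH2OH arm and the same C7 syringylmethyl arm, with a C2 axis through the midpoint of C8–C8'.
- Both C8–C9 and C8'–C9' bonds are disconnected by a twofold boronate one-carbon homologation, leading back to a vicinal C8,C8' bis(boronate).
- The bis(boronate) comes from enantioselective syn diboration of the E C8=C8' alkene of a 1,4-diarylbut-2-ene.
- That alkene is the self-metathesis dimer of O-benzylated 4-allyl-2,6-dimethoxyphenol; the benzyl ethers are removed last.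
- No ring is formed at any stage; the two arene rings are bought in with the allylphenol.

Key step: step 3

Assumption: (S)-Quinap is taken to deliver the (2R,3R) bis(boronate) from an E-1,2-dialkyl alkene; this sense is assumed rather than confirmed, and should a check by oxidising an aliquot of 6 to the 2,3-diol show the opposite face, (R)-Quinap is used with nothing else changed.

**Step 1**
Reactants: 1 4-allyl-2,6-dimethoxyphenol; 2 benzyl bromide
Product: 3 5-allyl-2-(benzyloxy)-1,3-dimethoxybenzene
Conditions: BnBr (1.2 equiv), K2CO3 (2 equiv), DMF, 60 °C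
Reagents that add atoms: benzyl bromide (compound 2), BrCc1ccccc1
Why: Williamson etherification of the phenoxide with a reactive benzylic bromide; the mild carbonate base should leave the allyl group unisomerised.

**Step 2**
Reactants: 3 5-allyl-2-(benzyloxy)-1,3-dimethoxybenzene (two molecules)
Product: 4 (E)-1,4-bis(4-benzyloxy-3,5-dimethoxyphenyl)but-2-ene
Conditions: second-generation Grubbs catalyst RuCl2(H2IMes)(PCy3)(=CHPh) (2 mol%), 1,4-benzoquinone (10 mol%), CH2Cl2, 40 °C, argon sweep; recrystallisation from EtOH–EtOAc
Reagents that add atoms: none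
Why: Olefin self-metathesis of a terminal allylarene, driven by loss of ethylene, with secondary metathesis favouring the E isomer, which as the more symmetrical dimer should be enriched by crystallisation; benzoquinone is added to suppress Ru–H migration of the alkene into conjugation.

**Step 3**
Reactants: 4 (E)-1,4-bis(4-benzyloxy-3,5-dimethoxyphenyl)but-2-ene; 5 bis(catecholato)diboron
Product: 8 (2R,3R)-2,3-bis(4-benzyloxy-3,5-dimethoxybenzyl)butane-1,4-diol, via vicinal bis(catecholboronate) 6 (not isolated), via homologated bis(catecholboronate) 7 (not isolated)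
Conditions: 5 (1.3 equiv), Rh(acac)(nbd) (5 mol%), (S)-Quinap (5 mol%), THF, rt; BrCH2Cl (6 equiv), n-BuLi (5 equiv), −78 °C to rt; 3 M aq NaOH, 30% H2O2, 0 °C to rt
Reagents that add atoms: bis(catecholato)diboron (compound 5), B1(B2Oc3ccccc3O2)Oc2ccccc2O1 (its atoms are carried in 6 and 7 and leave on oxidation); chloromethyllithium, [Li]CCl, made in the flask from bromochloromethane ClCBr and n-butyllithium [Li]CCCC (the two C9 carbons); hydrogen peroxide, OO (the two hydroxyl oxygens)
Why: Oxidative addition of the B–B bond of 5 to the monovalent rhodium–Quinap complex, alkene insertion into Rh–B and C–B reductive elimination place both boryl groups on one face of the alkene (the known Rh–Quinap enantioselective diboration of E-1,2-disubstituted alkenes), so syn addition to the E geometry of 4 can give only the C2-symmetric bis(boronate) 6 and not the meso isomer. Chloromethyllithium, generated beside 6 by Br–Li exchange, then forms an ate complex at each boron, and the C8 (C8') carbon migrates to CH2 with loss of chloride and retention of configuration, a twofold Matteson homologation that forms C8–C9 and C8'–C9' in 7; no ring is closed. Both stereocentres are set in the diboration: the like relative configuration by syn addition to the E alkene, the absolute (R,R) sense by the enantioface that the Quinap ligand selects, and both are carried unchanged through the stereoretentive 1,2-shift. The step needs enantiofacial selection on a symmetric E-alkene with two CH2 substituents, a class this catalyst is known to handle well, and it needs diboration to outrun rhodium-mediated migration of the alkene into conjugation with the arenes, which an excess of 5, a hydride-free catalyst precursor and room temperature should favour. Alkaline hydrogen peroxide then converts the two primary C–B bonds of 7, which do not involve the stereocentres, into the CH2OH groups of 8, and any meso diol arising from residual Z-alkene is a diastereomer that can be removed at this stage.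

**Step 4**
Reactants: 8 (2R,3R)-2,3-bis(4-benzyloxy-3,5-dimethoxybenzyl)butane-1,4-diol
Product: 9 5,5'-dimethoxysecoisolariciresinol, (2R,3R)-2,3-bis(4-hydroxy-3,5-dimethoxybenzyl)butane-1,4-diol
Conditions: H2 (1 atm), 10% Pd/C, EtOAc–MeOH, rt
Reagents that add atoms: none
Why: Catalytic hydrogenolysis of the two aryl benzyl ethers; the C7 benzylic C–C bonds, the aryl methyl ethers, the primary alcohols and the two stereocentres are inert to these conditions.

**Compound list**
1 | 4-allyl-2,6-dimethoxyphenol | C=CCc1cc(OC)c(O)c(OC)c1 | starting material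
2 | benzyl bromide | BrCc1ccccc1 | starting material
3 | 5-allyl-2-(benzyloxy)-1,3-dimethoxybenzene | C=CCc1cc(OC)c(OCc2ccccc2)c(OC)c1 | intermediate
4 | (E)-1,4-bis(4-benzyloxy-3,5-dimethoxyphenyl)but-2-ene | COc1cc(C/C=C/Cc2cc(OC)c(OCc3ccccc3)c(OC)c2)cc(OC)c1OCc1ccccc1 | intermediate
5 | bis(catecholato)diboron | B1(B2Oc3ccccc3O2)Oc2ccccc2O1 | starting material
6 | 2,2'-[(2R,3R)-1,4-bis(4-benzyloxy-3,5-dimethoxyphenyl)butane-2,3-diyl]bis(1,3,2-benzodioxaborole) | COc1cc(C[C@@H](B2Oc3ccccc3O2)[C@H](B2Oc3ccccc3O2)Cc2cc(OC)c(OCc3ccccc3)c(OC)c2)cc(OC)c1OCc1ccccc1 | intermediate (not isolated)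
7 | 2,2'-[(2R,3R)-2,3-bis(4-benzyloxy-3,5-dimethoxybenzyl)butane-1,4-diyl]bis(1,3,2-benzodioxaborole) | COc1cc(C[C@@H](CB2Oc3ccccc3O2)[C@H](CB2Oc3ccccc3O2)Cc2cc(OC)c(OCc3ccccc3)c(OC)c2)cc(OC)c1OCc1ccccc1 | intermediate (not isolated)
8 | (2R,3R)-2,3-bis(4-benzyloxy-3,5-dimethoxybenzyl)butane-1,4-diol | COc1cc(C[C@@H](CO)[C@H](CO)Cc2cc(OC)c(OCc3ccccc3)c(OC)c2)cc(OC)c1OCc1ccccc1 | intermediate
9 | 5,5'-dimethoxysecoisolariciresinol, (2R,3R)-2,3-bis(4-hydroxy-3,5-dimethoxybenzyl)butane-1,4-diol | COc1cc(C[C@@H](CO)[C@H](CO)Cc2cc(OC)c(O)c(OC)c2)cc(OC)c1O | target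

**Step count**
Total steps: 4. Longest linear sequence: 4 steps (1 → 3 → 4 → 8 → 9).

**Steps most likely to fail**

Step 3. The alkene may migrate into conjugation with an arene on rhodium before the B–B bond adds, the catalyst may discriminate the two enantiofaces poorly on this doubly benzylic substrate, or the catechol esters may homologate incompletely or by oxygen instead of carbon migration, leaving 1,2- or 1,3-diols. The fallback abandons the alkene and sets out from 3. Hydroboration–oxidation (9-BBN, THF; NaOH, H2O2) gives 3-(4-benzyloxy-3,5-dimethoxyphenyl)propan-1-ol F1. Oxidation (TEMPO, PhI(OAc)2, MeCN–H2O) gives 3-(4-benzyloxy-3,5-dimethoxyphenyl)propanoic acid F2. Pivaloyl chloride and Et3N convert it in the flask into the mixed pivalic anhydride F3, which acylates lithiated (S)-4-isopropyloxazolidin-2-one to give (S)-3-[3-(4-benzyloxy-3,5-dimethoxyphenyl)propanoyl]-4-isopropyloxazolidin-2-one F4. Oxidative homocoupling of its enolate (LiN(i-Pr)2, THF, −78 °C; then TiCl4) forms the C8–C8' bond and should give the (2R,3R)-2,3-bis(arylmethyl)succinyl bis-oxazolidinone F5, each enolate reacting on the face away from the isopropyl group. Reduction with LiBH4 (THF–MeOH, 0 °C) releases the auxiliary and rejoins the route at 8.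

Step 2. Ruthenium hydride species may move the allyl double bond into conjugation, after which secondary metathesis gives chain-shortened alkenes, or the E/Z mixture may not be resolved by crystallisation, so that the Z part ends as meso diol after step 3. The fallback sets out from 3 and builds the alkene by an E-selective olefination. Oxidative cleavage (K2OsO4·2H2O cat., NaIO4, 2,6-lutidine, dioxane–H2O) gives 2-(4-benzyloxy-3,5-dimethoxyphenyl)acetaldehyde F6. NaBH4 reduction of one portion gives 2-(4-benzyloxy-3,5-dimethoxyphenyl)ethanol F7. A Mitsunobu reaction with 1-phenyl-1H-tetrazole-5-thiol (PPh3, DIAD, THF) gives 5-{[2-(4-benzyloxy-3,5-dimethoxyphenyl)ethyl]sulfanyl}-1-phenyl-1H-tetrazole F8. Oxidation (H2O2, (NH4)6Mo7O24·4H2O, EtOH) gives 5-{[2-(4-benzyloxy-3,5-dimethoxyphenyl)ethyl]sulfonyl}-1-phenyl-1H-tetrazole F9. Julia–Kocienski olefination of F9 with the remaining F6 (KN(SiMe3)2, DME, −60 °C to rt) should give the E alkene and rejoins the route at 4.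

Step 4. The hydrogenolysis may stall at the mono-benzyl stage because each ether oxygen is flanked by two methoxy groups, or the palladium may be poisoned by boron or rhodium residues carried over from step 3. The fallback sets out from 8 and replaces reduction by Lewis-acid cleavage: BCl3 with pentamethylbenzene as benzyl-cation scavenger (CH2Cl2, −78 °C; MeOH quench) should remove both benzyl groups while leaving the aryl methyl ethers, and delivers 9 directly without a new intermediate.

**Further compounds**
F1 | step 3 | 3-(4-benzyloxy-3,5-dimethoxyphenyl)propan-1-ol | OCCCc1cc(OC)c(OCc2ccccc2)c(OC)c1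
F2 | step 3 | 3-(4-benzyloxy-3,5-dimethoxyphenyl)propanoic acid | OC(=O)CCc1cc(OC)c(OCc2ccccc2)c(OC)c1
F3 | step 3 | 3-(4-benzyloxy-3,5-dimethoxyphenyl)propanoic pivalic anhydride | CC(C)(C)C(=O)OC(=O)CCc1cc(OC)c(OCc2ccccc2)c(OC)c1
F4 | step 3 | (S)-3-[3-(4-benzyloxy-3,5-dimethoxyphenyl)propanoyl]-4-isopropyloxazolidin-2-one | CC(C)[C@H]1COC(=O)N1C(=O)CCc1cc(OC)c(OCc2ccccc2)c(OC)c1
F5 | step 3 | (4S,4'S)-3,3'-[(2R,3R)-2,3-bis(4-benzyloxy-3,5-dimethoxybenzyl)succinyl]bis(4-isopropyloxazolidin-2-one) | CC(C)[C@H]1COC(=O)N1C(=O)[C@H](Cc1cc(OC)c(OCc2ccccc2)c(OC)c1)[C@@H](Cc1cc(OC)c(OCc2ccccc2)c(OC)c1)C(=O)N1[C@@H](C(C)C)COC1=O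
F6 | step 2 | 2-(4-benzyloxy-3,5-dimethoxyphenyl)acetaldehyde | O=CCc1cc(OC)c(OCc2ccccc2)c(OC)c1
F7 | step 2 | 2-(4-benzyloxy-3,5-dimethoxyphenyl)ethanol | OCCc1cc(OC)c(OCc2ccccc2)c(OC)c1
F8 | step 2 | 5-{[2-(4-benzyloxy-3,5-dimethoxyphenyl)ethyl]sulfanyl}-1-phenyl-1H-tetrazole | COc1cc(CCSc2nnnn2-c2ccccc2)cc(OC)c1OCc1ccccc1
F9 | step 2 | 5-{[2-(4-benzyloxy-3,5-dimethoxyphenyl)ethyl]sulfonyl}-1-phenyl-1H-tetrazole | COc1cc(CCS(=O)(=O)c2nnnn2-c2ccccc2)cc(OC)c1OCc1ccccc1
F0 | step 4 | none | none
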